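The numbering is that of the clerodanes (ring A = C1–C5 and C10, ring B = C5–C10). The retrosynthesis cuts O–C2 and unmasks C4=C18, then cuts C12–C13, C1–C10, C2–C3, C4–C18, C9–C11, C8–C17 and C4–C5.
Enabling feature: C10 is a lone methine between the quaternary carbons C5 and C9 and lies three bonds from the C3 carbonyl (C10–C1–C2–C3), with H10 cis to the C5 methyl. A C10 radical can therefore come from a carbinol without β-hydrogen and be caught by a vinyl ketone arm on C5.
Forward order: the ring of 2,6-dimethylphenol becomes ring B (phenol carbon = C10, para carbon = C7) and is fully substituted first. Ring A closes in step 17, C13–C16 are joined in step 21, and the 4-methylene diosphenol is unveiled last.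
C18 is added before ring A exists and passes through the ring closure as a phenylthiomethyl group on C4, so no late regiochemical choice between C2 and C4 arises.
Stereochemistry: two independent catalysts set C5 (Pd/(R)-t-BuPHOX allylation) and C7 (Ru transfer hydrogenation). C8 is set anti to O7, C9 anti to the C8 methyl, C10 by the axial C5 arm, and 13E by a stereodefined enol triflate.

Key step: step 17

Remark on descriptors: α and β refer to the usual drawing with ring A on the left, C10 above C5 and the C5 methyl (C19) pointing up (β).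
Assumption: (R)-t-BuPHOX and the (S,S)-Ru catalyst are taken to show the facial sense known for 2-methylcyclohexanone enol carbonates and for alkenyl alkyl ketones. If not, the mirror-image ligand is used.
Remark on mixtures: the centres C4 (step 10) and C3 (step 11) are not controlled and are carried as epimer mixtures. C3 is erased in step 16, the C10 carbinol centre in step 17, and C4 in step 22.

Step 1
Reactants: 1 2,6-dimethylphenol
Product: 3 4,4-dimethoxy-2,6-dimethylcyclohexa-2,5-dien-1-one, via 4-methoxy-2,6-dimethylphenol 2 (not isolated)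
Conditions: PhI(OAc)2 (2.1 equiv), MeOH, 0 °C to rt
Reagents that add atoms: methanol (CO)
Why: Twofold hypervalent-iodine oxidation of a para-unsubstituted phenol in methanol (oxidative dearomatisation) gives first the 4-methoxyphenol and then the p-quinone monoketal, and no stereocentre is formed.

Step 2
Reactants: 3 4,4-dimethoxy-2,6-dimethylcyclohexa-2,5-dien-1-one
Product: 5 allyl 4,4-dimethoxy-2,6-dimethylcyclohexa-1,5-dien-1-yl carbonate, via lithium dienolate 4 (not isolated)
Conditions: LiBH(s-Bu)3 (1.05 equiv), THF, −78 °C; ClCO2CH2CH=CH2, −78 to 0 °C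
Reagents that add atoms: allyl chloroformate (C=CCOC(=O)Cl)
Why: The two flanking methyl groups keep the bulky borohydride off the carbonyl, so hydride adds 1,4 to one of the two equivalent unsubstituted β-carbons (conjugate reduction), and the chloroformate traps the enolate on oxygen (reductive enolate trapping), which fixes the enolate at C5.

Step 3
Reactants: 5 allyl 4,4-dimethoxy-2,6-dimethylcyclohexa-1,5-dien-1-yl carbonate
Product: 6 (6S)-6-allyl-4,4-dimethoxy-2,6-dimethylcyclohex-2-en-1-one
Conditions: Pd2(dba)3 (2.5 mol %), (R)-t-BuPHOX (6 mol %), THF, 25 °C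
Reagents that add atoms: none
Why: In this decarboxylative asymmetric allylic alkylation (Tsuji type), loss of CO2 gives a chiral Pd enolate/allyl pair that recombines only at C5, and because the substrate is achiral the ligand alone sets the quaternary centre (allyl α, methyl β, the spatial series of (R)-2-allyl-2-methylcyclohexanone).

Step 4
Reactants: 6 (6S)-6-allyl-4,4-dimethoxy-2,6-dimethylcyclohex-2-en-1-one
Product: 7 (6S)-6-allyl-2,6-dimethylcyclohex-2-ene-1,4-dione
Conditions: 1 M aq. HCl, THF, 0 °C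
Reagents that add atoms: water (O)
Why: Acid hydrolysis of an allylic dimethyl ketal is fast, aromatisation is impossible because C5 is quaternary, and C5 is untouched.

Step 5
Reactants: 7 (6S)-6-allyl-2,6-dimethylcyclohex-2-ene-1,4-dione
Product: 8 (4S,6S)-6-allyl-4-hydroxy-2,6-dimethylcyclohex-2-en-1-one
Conditions: RuCl(p-cymene)[(S,S)-TsDPEN] (1 mol %), KOH (2 mol %), i-PrOH, rt
Reagents that add atoms: none
Why: Noyori-type asymmetric transfer hydrogenation reduces the open C7 carbonyl and spares the C10 carbonyl next to quaternary C5 (as in the reduction of ketoisophorone to 4-hydroxyisophorone), and the catalyst sets C7 (7β-OH), so the minor C5 antipode becomes a diastereomer that should be separable.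

Step 6
Reactants: 8 (4S,6S)-6-allyl-4-hydroxy-2,6-dimethylcyclohex-2-en-1-one
Product: 9 (4S,6S)-6-allyl-4-(tert-butyldimethylsilyloxy)-2,6-dimethylcyclohex-2-en-1-one
Conditions: TBSCl, imidazole, DMF, rt
Reagents that add atoms: tert-butyldimethylsilyl chloride (CC(C)(C)[Si](C)(C)Cl)
Why: Standard silylation of a secondary allylic alcohol puts a bulky non-coordinating group on O7, which the next step needs as its steering element.

Step 7
Reactants: 9 (4S,6S)-6-allyl-4-(tert-butyldimethylsilyloxy)-2,6-dimethylcyclohex-2-en-1-one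
Product: 10 (3S,4S,6S)-6-allyl-4-(tert-butyldimethylsilyloxy)-2,3,6-trimethyl-1-(trimethylsilyloxy)cyclohex-1-ene
Conditions: Me2CuLi (from MeLi and CuBr·SMe2), TMSCl, Et2O/THF, −78 °C
Reagents that add atoms: lithium dimethylcuprate ([Li+].C[Cu-]C); chlorotrimethylsilane (C[Si](C)(C)Cl)
Why: In this TMSCl-accelerated cuprate 1,4-addition, methyl enters C8 anti to the pseudoaxial 7β-silyloxy group (the usual trans result for 4-oxygenated cyclohexenones), which sets C8 (methyl α), and the enolate is stored regiospecifically as its silyl enol ether.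

Step 8
Reactants: 10 (3S,4S,6S)-6-allyl-4-(tert-butyldimethylsilyloxy)-2,3,6-trimethyl-1-(trimethylsilyloxy)cyclohex-1-ene
Product: 12 ethyl 2-[(1S,2S,3S,5S)-5-allyl-3-(tert-butyldimethylsilyloxy)-1,2,5-trimethyl-6-oxocyclohexyl]acetate, via lithium enolate 11 (not isolated)
Conditions: MeLi, THF, 0 °C; DMPU, ICH2CO2Et, −78 to 0 °C
Reagents that add atoms: ethyl iodoacetate (CCOC(=O)CI)
Why: The lithium enolate is released regiospecifically from the silyl enol ether and alkylated (SN2) by a reactive α-iodo ester, which should enter from the β face, anti to the vicinal C8 methyl and to the pseudoaxial α-allyl group on C5 (the usual trans outcome of conjugate addition then alkylation), setting quaternary C9 (C11 β, methyl α).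

Step 9
Reactants: 12 ethyl 2-[(1S,2S,3S,5S)-5-allyl-3-(tert-butyldimethylsilyloxy)-1,2,5-trimethyl-6-oxocyclohexyl]acetate
Product: 14 ethyl 2-[(1S,2S,3S,5R)-3-(tert-butyldimethylsilyloxy)-1,2,5-trimethyl-6-oxo-5-(2-oxoethyl)cyclohexyl]acetate, via secondary ozonide 13 (not isolated)
Conditions: O3, CH2Cl2, −78 °C; PPh3, −78 °C to rt
Reagents that add atoms: ozone ([O-][O+]=O)
Why: Ozonolysis with reductive work-up cleaves the only C=C bond and leaves C4–C3 as an acetaldehyde arm, while silyl ether, ester and ketone are inert.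

Step 10
Reactants: 14 ethyl 2-[(1S,2S,3S,5R)-3-(tert-butyldimethylsilyloxy)-1,2,5-trimethyl-6-oxo-5-(2-oxoethyl)cyclohexyl]acetate
Product: 16 ethyl 2-[(1S,2S,3S,5R)-3-(tert-butyldimethylsilyloxy)-1,2,5-trimethyl-6-oxo-5-[1-oxo-3-(phenylsulfanyl)propan-2-yl]cyclohexyl]acetate (C4 epimers), via enal 15 (not isolated)
Conditions: 37% aq. CH2O (1.05 equiv), pyrrolidine and EtCO2H (20 mol % each), i-PrOH, 45 °C; PhSH, Et3N (cat.), rt
Reagents that add atoms: formaldehyde (C=O); thiophenol (Sc1ccccc1)
Why: The amine-catalysed Mannich condensation (α-methylenation of an aldehyde) can act only at C4 because the C10 ketone has no α-hydrogen, and thia-Michael addition masks the enal at once so that C18 travels as a robust sulfide, the uncontrolled C4 centre vanishing in step 22.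

Step 11
Reactants: 16 ethyl 2-[(1S,2S,3S,5R)-3-(tert-butyldimethylsilyloxy)-1,2,5-trimethyl-6-oxo-5-[1-oxo-3-(phenylsulfanyl)propan-2-yl]cyclohexyl]acetate
Product: 17 ethyl 2-[(1S,2S,3S,5R)-3-(tert-butyldimethylsilyloxy)-5-[3-hydroxy-1-(phenylsulfanyl)pent-4-en-2-yl]-1,2,5-trimethyl-6-oxocyclohexyl]acetate (C3 and C4 epimers)
Conditions: CH2=CHMgBr (1.2 equiv), THF, −78 °C
Reagents that add atoms: vinylmagnesium bromide (C=C[Mg]Br)
Why: Grignard 1,2-addition to the aldehyde at low temperature is faster than attack on the ester, on the ketone shielded by two quaternary carbons, or loss of thiolate, and the new C3 carbinol centre needs no control.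

Step 12
Reactants: 17 ethyl 2-[(1S,2S,3S,5R)-3-(tert-butyldimethylsilyloxy)-5-[3-hydroxy-1-(phenylsulfanyl)pent-4-en-2-yl]-1,2,5-trimethyl-6-oxocyclohexyl]acetate
Product: 18 (1R,2S,3S,4S,6R)-4-(tert-butyldimethylsilyloxy)-2-(2-hydroxyethyl)-6-[3-hydroxy-1-(phenylsulfanyl)pent-4-en-2-yl]-2,3,6-trimethylcyclohexan-1-ol
Conditions: LiAlH4, Et2O, 0 °C to reflux
Reagents that add atoms: none
Why: Hydride reduction takes the ester to the C12 alcohol and the hindered C10 ketone to the carbinol in one operation, hydride reaching C10 from the β face away from the axial α groups on C5 and C9 (10α-OH expected, a centre that is erased later).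

Step 13
Reactants: 18 (1R,2S,3S,4S,6R)-4-(tert-butyldimethylsilyloxy)-2-(2-hydroxyethyl)-6-[3-hydroxy-1-(phenylsulfanyl)pent-4-en-2-yl]-2,3,6-trimethylcyclohexan-1-ol
Product: 19 (1R,2S,3S,4S,6R)-4-(tert-butyldimethylsilyloxy)-2-[2-(tert-butyldimethylsilyloxy)ethyl]-6-[3-(tert-butyldimethylsilyloxy)-1-(phenylsulfanyl)pent-4-en-2-yl]-2,3,6-trimethylcyclohexan-1-ol
Conditions: TBSCl (2.3 equiv), imidazole, DMF, rt
Reagents that add atoms: tert-butyldimethylsilyl chloride (CC(C)(C)[Si](C)(C)Cl)
Why: In this selective silylation the primary C12 and the allylic C3 hydroxyls react, whereas the C10 hydroxyl between two quaternary carbons is too crowded for the silyl chloride.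

Step 14
Reactants: 19 (1R,2S,3S,4S,6R)-4-(tert-butyldimethylsilyloxy)-2-[2-(tert-butyldimethylsilyloxy)ethyl]-6-[3-(tert-butyldimethylsilyloxy)-1-(phenylsulfanyl)pent-4-en-2-yl]-2,3,6-trimethylcyclohexan-1-ol
Product: 21 O-{(1R,2S,3S,4S,6R)-4-(tert-butyldimethylsilyloxy)-2-[2-(tert-butyldimethylsilyloxy)ethyl]-6-[3-(tert-butyldimethylsilyloxy)-1-(phenylsulfanyl)pent-4-en-2-yl]-2,3,6-trimethylcyclohexyl} S-methyl carbonodithioate, via potassium xanthate 20 (not isolated)
Conditions: KN(SiMe3)2, THF, −78 °C; CS2, −78 to 0 °C; MeI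
Reagents that add atoms: carbon disulfide (S=C=S); iodomethane (CI)
Why: In this xanthate formation (first half of the Barton–McCombie sequence) the potassium alkoxide adds to small, linear CS2 even at a crowded carbinol and the salt is S-methylated, and the step is placed here because no carbonyl or other base-sensitive group is present.

Step 15
Reactants: 21 the tris-silylated S-methyl xanthate
Product: 22 O-{(1R,2S,3S,4S,6R)-4-hydroxy-2-(2-hydroxyethyl)-6-[3-hydroxy-1-(phenylsulfanyl)pent-4-en-2-yl]-2,3,6-trimethylcyclohexyl} S-methyl carbonodithioate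
Conditions: HF·pyridine, pyridine, THF, 0 °C to rt
Reagents that add atoms: none
Why: Buffered fluoride desilylation frees the three hydroxyls at once, and xanthate, sulfide and allylic alcohol tolerate pyridine-buffered HF.

Step 16
Reactants: 22 O-{(1R,2S,3S,4S,6R)-4-hydroxy-2-(2-hydroxyethyl)-6-[3-hydroxy-1-(phenylsulfanyl)pent-4-en-2-yl]-2,3,6-trimethylcyclohexyl} S-methyl carbonodithioate
Product: 23 O-{(1R,2S,3S,4S,6R)-4-hydroxy-2-(2-hydroxyethyl)-2,3,6-trimethyl-6-[3-oxo-1-(phenylsulfanyl)pent-4-en-2-yl]cyclohexyl} S-methyl carbonodithioate (C4 epimers)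
Conditions: MnO2 (activated, excess), CH2Cl2, rt
Reagents that add atoms: none
Why: Allylic-selective MnO2 oxidation turns only the C3 vinyl carbinol into the vinyl ketone, leaves the saturated C7 and C12 hydroxyls, the sulfide and the xanthate alone, and merges the C3 epimers.

Step 17
Reactants: 23 O-{(1R,2S,3S,4S,6R)-4-hydroxy-2-(2-hydroxyethyl)-2,3,6-trimethyl-6-[3-oxo-1-(phenylsulfanyl)pent-4-en-2-yl]cyclohexyl} S-methyl carbonodithioate
Product: 24 (5S,7S,8S,9R,10R)-7,12-dihydroxy-18-(phenylsulfanyl)-13,14,15,16-tetranorclerodan-3-one (cis-fused decalone with H10 and C19 both β; C4 epimers)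
Conditions: Bu3SnH (1.3 equiv) and AIBN (0.2 equiv) in PhH added by syringe pump over 10 h to 23 (2 mM) in PhH, reflux
Reagents that add atoms: none
Why: Bu3Sn radicals add to the thiocarbonyl sulfur of 23 and the adduct fragments at the C10–O bond (Barton–McCombie mode, helped by relief of strain and free of Chugaev elimination because C5 and C9 carry no hydrogen), the nucleophilic secondary C10 radical adds to the unsubstituted β-carbon C1 of the vinyl ketone, and the resulting C2 α-keto radical takes hydrogen from Bu3SnH. The closest known reaction type is the tin hydride mediated Giese-type cyclisation of 4-oxohex-5-enyl radicals, which gives cyclohexanones. Ring A closes in the 6-endo-trig mode, because with the sp2 carbon C3 inside the forming ring the 5-exo transition state at C2 is strained and would leave an unstabilised primary radical, whereas attack at C1 is polarity matched and gives a stabilised radical. C10 is the only new stereocentre and the tether sets it: ring B prefers the chair with O7, C17 and C11 equatorial, the C5 arm is then axial on the α face and reaches only the α lobe of the planar radical, so H10 ends β and cis to C19, while a trans fusion would need the other chair with three syn-axial β substituents. The step needs ring closure to outrun hydrogen transfer to C10 and needs tin to attack C=S rather than the enone, which high dilution, slow addition of Bu3SnH, the thiophilicity of tin radicals and the reversibility of their addition to enones should secure. The phenylthiomethyl group on C4 is a spectator that carries C18, keeps C4 sp3 (an alkene at C4 would open a homoallyl rearrangement of the C10 radical) and stays intact because alkyl phenyl sulfides react only slowly with tin radicals.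

Step 18
Reactants: 24 (5S,7S,8S,9R,10R)-7,12-dihydroxy-18-(phenylsulfanyl)-13,14,15,16-tetranorclerodan-3-one
Product: 25 (5S,7S,8S,9R,10R)-7-hydroxy-12-iodo-18-(phenylsulfanyl)-13,14,15,16-tetranorclerodan-3-one
Conditions: I2, PPh3, imidazole, CH2Cl2, 0 °C
Reagents that add atoms: iodine (II)
Why: Appel-type iodination is an SN2 process and so picks the primary C12 hydroxyl over the secondary C7 hydroxyl next to the C8 methyl.

Step 19
Reactants: 25 (5S,7S,8S,9R,10R)-7-hydroxy-12-iodo-18-(phenylsulfanyl)-13,14,15,16-tetranorclerodan-3-one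
Product: 26 (5S,7S,8S,9R,10R)-7-acetoxy-12-iodo-18-(phenylsulfanyl)-13,14,15,16-tetranorclerodan-3-one
Conditions: Ac2O, pyridine, DMAP (cat.), CH2Cl2, rt
Reagents that add atoms: acetic anhydride (CC(=O)OC(C)=O)
Why: DMAP-catalysed acylation of the only remaining hydroxyl installs the C7 acetate with retention, and no later step uses a strong base or nucleophile.

Step 20
Reactants: 27 tert-butyl acetoacetate
Product: 28 tert-butyl (2E)-3-(trifluoromethylsulfonyloxy)but-2-enoate
Conditions: Tf2O, aq. Me4NOH, hexanes, 5 °C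
Reagents that add atoms: trifluoromethanesulfonic anhydride (O=S(=O)(OS(=O)(=O)C(F)(F)F)C(F)(F)F)
Why: Enol triflation of a β-keto ester through its non-chelated tetraalkylammonium enolate gives the E enol triflate (triflate trans to the ester), the geometry needed for C13=C14.

Step 21
Reactants: 26 (5S,7S,8S,9R,10R)-7-acetoxy-12-iodo-18-(phenylsulfanyl)-13,14,15,16-tetranorclerodan-3-one; 28 tert-butyl (2E)-3-(trifluoromethylsulfonyloxy)but-2-enoate
Product: 30 tert-butyl (5S,7S,8S,9R,10R,13E)-7-acetoxy-3-oxo-18-(phenylsulfanyl)clerod-13-en-15-oate, via alkylzinc iodide 29 (not isolated)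
Conditions: Zn dust (activated with BrCH2CH2Br and TMSCl), LiCl, THF, 35 °C; 28, Pd(PPh3)4 (5 mol %), THF, rt
Reagents that add atoms: none
Why: Zinc inserts into the primary iodide to give an alkylzinc iodide that tolerates ketone, acetate and sulfide, and the sp3–sp2 Negishi coupling proceeds with retention at the alkenyl triflate, which forms C12–C13 and fixes the 13E geometry.

Step 22
Reactants: 30 tert-butyl (5S,7S,8S,9R,10R,13E)-7-acetoxy-3-oxo-18-(phenylsulfanyl)clerod-13-en-15-oate
Product: 32 tert-butyl (5S,7S,8S,9R,10R,13E)-7-acetoxy-3-oxocleroda-4(18),13-dien-15-oate, via sulfoxide 31 (not isolated)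
Conditions: m-CPBA (1.0 equiv), CH2Cl2, −78 °C; PhMe, 60 °C
Reagents that add atoms: none
Why: Sulfide oxidation is far faster than attack of the peracid on the electron-poor enoate or the ketone, and sulfoxide syn elimination through the acidic C4–H unveils C4=C18, which quaternary C5 shields against dimerisation.

Step 23
Reactants: 32 tert-butyl (5S,7S,8S,9R,10R,13E)-7-acetoxy-3-oxocleroda-4(18),13-dien-15-oate
Product: 35 tert-butyl (5S,7S,8S,9R,10R,13E)-7-acetoxy-2-hydroxy-3-oxocleroda-4(18),13-dien-15-oate (C2 epimers), via TMS dienol ether 33 (not isolated), via 2-trimethylsilyloxy ketone 34 (not isolated)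
Conditions: TMSOTf, Et3N, CH2Cl2, −78 to 0 °C; m-CPBA, CH2Cl2/hexane, −15 °C; 1 M aq. citric acid, THF
Reagents that add atoms: 3-chloroperoxybenzoic acid (OOC(=O)c1cccc(Cl)c1)
Why: Soft enolisation can go only towards C2 because C4 no longer bears hydrogen and it spares both esters, and the Rubottom oxidation attacks the electron-rich silyl enol ether bond rather than the electron-poor alkenes, the C2 carbinol centre being erased in the next step.

Step 24
Reactants: 35 tert-butyl (5S,7S,8S,9R,10R,13E)-7-acetoxy-2-hydroxy-3-oxocleroda-4(18),13-dien-15-oate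
Product: 37 tert-butyl (5S,7S,8S,9R,10R,13E)-7-acetoxy-2-hydroxy-3-oxocleroda-1,4(18),13-trien-15-oate, via 2,3-diketone 36 (not isolated)
Conditions: Dess–Martin periodinane, CH2Cl2, rt
Reagents that add atoms: none
Why: Dess–Martin oxidation of the acyloin gives the 2,3-diketone, which can enolise only towards C1 and so settles as the conjugated diosphenol under neutral conditions that leave C10 alone.

Step 25
Reactants: 37 tert-butyl (5S,7S,8S,9R,10R,13E)-7-acetoxy-2-hydroxy-3-oxocleroda-1,4(18),13-trien-15-oate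
Product: 38 (5S,7S,8S,9R,10R,13E)-7-acetoxy-2-hydroxy-3-oxocleroda-1,4(18),13-trien-15-oic acid (CNP0192653.1)
Conditions: CF3CO2H/CH2Cl2 (1:4), 0 °C to rt
Reagents that add atoms: none
Why: Acidolysis of the tert-butyl ester (E1 loss of isobutene) frees the acid without base or nucleophile, so the acetate, the diosphenol, the exocyclic enone and the 13E alkene persist.

Compound list
1 | 2,6-dimethylphenol | Cc1cccc(C)c1O | starting material
2 | 4-methoxy-2,6-dimethylphenol | COc1cc(C)c(O)c(C)c1 | intermediate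
3 | 4,4-dimethoxy-2,6-dimethylcyclohexa-2,5-dien-1-one | COC1(OC)C=C(C)C(=O)C(C)=C1 | intermediate
4 | lithium 4,4-dimethoxy-2,6-dimethylcyclohexa-1,5-dien-1-olate | [Li+].[O-]C1=C(C)CC(OC)(OC)C=C1C | intermediate
5 | allyl 4,4-dimethoxy-2,6-dimethylcyclohexa-1,5-dien-1-yl carbonate | C=CCOC(=O)OC1=C(C)CC(OC)(OC)C=C1C | intermediate
6 | (6S)-6-allyl-4,4-dimethoxy-2,6-dimethylcyclohex-2-en-1-one | C=CC[C@@]1(C)CC(OC)(OC)C=C(C)C1=O | intermediate
7 | (6S)-6-allyl-2,6-dimethylcyclohex-2-ene-1,4-dione | C=CC[C@@]1(C)CC(=O)C=C(C)C1=O | intermediate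
8 | (4S,6S)-6-allyl-4-hydroxy-2,6-dimethylcyclohex-2-en-1-one | C=CC[C@@]1(C)C[C@H](O)C=C(C)C1=O | intermediate
9 | (4S,6S)-6-allyl-4-(tert-butyldimethylsilyloxy)-2,6-dimethylcyclohex-2-en-1-one | C=CC[C@@]1(C)C[C@H](O[Si](C)(C)C(C)(C)C)C=C(C)C1=O | intermediate
10 | (3S,4S,6S)-6-allyl-4-(tert-butyldimethylsilyloxy)-2,3,6-trimethyl-1-(trimethylsilyloxy)cyclohex-1-ene | C=CC[C@@]1(C)C[C@H](O[Si](C)(C)C(C)(C)C)[C@@H](C)C(C)=C1O[Si](C)(C)C | intermediate
11 | lithium (3S,4S,6S)-6-allyl-4-(tert-butyldimethylsilyloxy)-2,3,6-trimethylcyclohex-1-en-1-olate | C=CC[C@@]1(C)C[C@H](O[Si](C)(C)C(C)(C)C)[C@@H](C)C(C)=C1[O-].[Li+] | intermediate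
12 | ethyl 2-[(1S,2S,3S,5S)-5-allyl-3-(tert-butyldimethylsilyloxy)-1,2,5-trimethyl-6-oxocyclohexyl]acetate | C=CC[C@@]1(C)C[C@H](O[Si](C)(C)C(C)(C)C)[C@@H](C)[C@](C)(CC(=O)OCC)C1=O | intermediate
13 | secondary ozonide (1,2,4-trioxolane) of the allyl group of 12 | C2OOC(O2)C[C@@]1(C)C[C@H](O[Si](C)(C)C(C)(C)C)[C@@H](C)[C@](C)(CC(=O)OCC)C1=O | intermediate
14 | ethyl 2-[(1S,2S,3S,5R)-3-(tert-butyldimethylsilyloxy)-1,2,5-trimethyl-6-oxo-5-(2-oxoethyl)cyclohexyl]acetate | O=CC[C@@]1(C)C[C@H](O[Si](C)(C)C(C)(C)C)[C@@H](C)[C@](C)(CC(=O)OCC)C1=O | intermediate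
15 | ethyl 2-[(1S,2S,3S,5R)-3-(tert-butyldimethylsilyloxy)-1,2,5-trimethyl-6-oxo-5-(3-oxoprop-1-en-2-yl)cyclohexyl]acetate | O=CC(=C)[C@@]1(C)C[C@H](O[Si](C)(C)C(C)(C)C)[C@@H](C)[C@](C)(CC(=O)OCC)C1=O | intermediate
16 | ethyl 2-[(1S,2S,3S,5R)-3-(tert-butyldimethylsilyloxy)-1,2,5-trimethyl-6-oxo-5-[1-oxo-3-(phenylsulfanyl)propan-2-yl]cyclohexyl]acetate (C4 epimers) | O=CC(CSc2ccccc2)[C@@]1(C)C[C@H](O[Si](C)(C)C(C)(C)C)[C@@H](C)[C@](C)(CC(=O)OCC)C1=O | intermediate
17 | ethyl 2-[(1S,2S,3S,5R)-3-(tert-butyldimethylsilyloxy)-5-[3-hydroxy-1-(phenylsulfanyl)pent-4-en-2-yl]-1,2,5-trimethyl-6-oxocyclohexyl]acetate (C3 and C4 epimers) | C=CC(O)C(CSc2ccccc2)[C@@]1(C)C[C@H](O[Si](C)(C)C(C)(C)C)[C@@H](C)[C@](C)(CC(=O)OCC)C1=O | intermediate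
18 | (1R,2S,3S,4S,6R)-4-(tert-butyldimethylsilyloxy)-2-(2-hydroxyethyl)-6-[3-hydroxy-1-(phenylsulfanyl)pent-4-en-2-yl]-2,3,6-trimethylcyclohexan-1-ol | C=CC(O)C(CSc2ccccc2)[C@@]1(C)C[C@H](O[Si](C)(C)C(C)(C)C)[C@@H](C)[C@](C)(CCO)[C@H]1O | intermediate
19 | (1R,2S,3S,4S,6R)-4-(tert-butyldimethylsilyloxy)-2-[2-(tert-butyldimethylsilyloxy)ethyl]-6-[3-(tert-butyldimethylsilyloxy)-1-(phenylsulfanyl)pent-4-en-2-yl]-2,3,6-trimethylcyclohexan-1-ol | C=CC(O[Si](C)(C)C(C)(C)C)C(CSc2ccccc2)[C@@]1(C)C[C@H](O[Si](C)(C)C(C)(C)C)[C@@H](C)[C@](C)(CCO[Si](C)(C)C(C)(C)C)[C@H]1O | intermediate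
20 | potassium O-alkyl dithiocarbonate (xanthate salt) of 19 | C=CC(O[Si](C)(C)C(C)(C)C)C(CSc2ccccc2)[C@@]1(C)C[C@H](O[Si](C)(C)C(C)(C)C)[C@@H](C)[C@](C)(CCO[Si](C)(C)C(C)(C)C)[C@H]1OC(=S)[S-].[K+] | intermediate
21 | O-alkyl S-methyl carbonodithioate of 19 (10α-xanthate with silyl ethers at O3, O7 and O12) | C=CC(O[Si](C)(C)C(C)(C)C)C(CSc2ccccc2)[C@@]1(C)C[C@H](O[Si](C)(C)C(C)(C)C)[C@@H](C)[C@](C)(CCO[Si](C)(C)C(C)(C)C)[C@H]1OC(=S)SC | intermediate
22 | O-{(1R,2S,3S,4S,6R)-4-hydroxy-2-(2-hydroxyethyl)-6-[3-hydroxy-1-(phenylsulfanyl)pent-4-en-2-yl]-2,3,6-trimethylcyclohexyl} S-methyl carbonodithioate | C=CC(O)C(CSc2ccccc2)[C@@]1(C)C[C@H](O)[C@@H](C)[C@](C)(CCO)[C@H]1OC(=S)SC | intermediate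
23 | O-{(1R,2S,3S,4S,6R)-4-hydroxy-2-(2-hydroxyethyl)-2,3,6-trimethyl-6-[3-oxo-1-(phenylsulfanyl)pent-4-en-2-yl]cyclohexyl} S-methyl carbonodithioate (key-step precursor) | C=CC(=O)C(CSc2ccccc2)[C@@]1(C)C[C@H](O)[C@@H](C)[C@](C)(CCO)[C@H]1OC(=S)SC | intermediate
24 | (5S,7S,8S,9R,10R)-7,12-dihydroxy-18-(phenylsulfanyl)-13,14,15,16-tetranorclerodan-3-one (key-step product) | c3ccccc3SCC1C(=O)CC[C@@H]2[C@@](C)(CCO)[C@H](C)[C@@H](O)C[C@]12C | intermediate
25 | (5S,7S,8S,9R,10R)-7-hydroxy-12-iodo-18-(phenylsulfanyl)-13,14,15,16-tetranorclerodan-3-one | c3ccccc3SCC1C(=O)CC[C@@H]2[C@@](C)(CCI)[C@H](C)[C@@H](O)C[C@]12C | intermediate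
26 | (5S,7S,8S,9R,10R)-7-acetoxy-12-iodo-18-(phenylsulfanyl)-13,14,15,16-tetranorclerodan-3-one | c3ccccc3SCC1C(=O)CC[C@@H]2[C@@](C)(CCI)[C@H](C)[C@@H](OC(C)=O)C[C@]12C | intermediate
27 | tert-butyl acetoacetate | CC(=O)CC(=O)OC(C)(C)C | starting material
28 | tert-butyl (2E)-3-(trifluoromethylsulfonyloxy)but-2-enoate | FC(F)(F)S(=O)(=O)O/C(C)=C/C(=O)OC(C)(C)C | intermediate
29 | C12 alkylzinc iodide derived from 26 | c3ccccc3SCC1C(=O)CC[C@@H]2[C@@](C)(CC[Zn]I)[C@H](C)[C@@H](OC(C)=O)C[C@]12C | intermediate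
30 | tert-butyl (5S,7S,8S,9R,10R,13E)-7-acetoxy-3-oxo-18-(phenylsulfanyl)clerod-13-en-15-oate | c3ccccc3SCC1C(=O)CC[C@@H]2[C@@](C)(CC/C(C)=C/C(=O)OC(C)(C)C)[C@H](C)[C@@H](OC(C)=O)C[C@]12C | intermediate
31 | 18-phenylsulfinyl analogue (sulfoxide) of 30 | O=S(c3ccccc3)CC1C(=O)CC[C@@H]2[C@@](C)(CC/C(C)=C/C(=O)OC(C)(C)C)[C@H](C)[C@@H](OC(C)=O)C[C@]12C | intermediate
32 | tert-butyl (5S,7S,8S,9R,10R,13E)-7-acetoxy-3-oxocleroda-4(18),13-dien-15-oate | C=C1C(=O)CC[C@@H]2[C@@](C)(CC/C(C)=C/C(=O)OC(C)(C)C)[C@H](C)[C@@H](OC(C)=O)C[C@]12C | intermediate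
33 | 3-trimethylsilyloxy-2,4(18)-diene (TMS dienol ether) of 32 | C=C1C(O[Si](C)(C)C)=CC[C@@H]2[C@@](C)(CC/C(C)=C/C(=O)OC(C)(C)C)[C@H](C)[C@@H](OC(C)=O)C[C@]12C | intermediate
34 | 2-trimethylsilyloxy derivative of 32 | C=C1C(=O)C(O[Si](C)(C)C)C[C@@H]2[C@@](C)(CC/C(C)=C/C(=O)OC(C)(C)C)[C@H](C)[C@@H](OC(C)=O)C[C@]12C | intermediate
35 | tert-butyl (5S,7S,8S,9R,10R,13E)-7-acetoxy-2-hydroxy-3-oxocleroda-4(18),13-dien-15-oate (C2 epimers) | C=C1C(=O)C(O)C[C@@H]2[C@@](C)(CC/C(C)=C/C(=O)OC(C)(C)C)[C@H](C)[C@@H](OC(C)=O)C[C@]12C | intermediate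
36 | tert-butyl (5S,7S,8S,9R,10R,13E)-7-acetoxy-2,3-dioxocleroda-4(18),13-dien-15-oate | C=C1C(=O)C(=O)C[C@@H]2[C@@](C)(CC/C(C)=C/C(=O)OC(C)(C)C)[C@H](C)[C@@H](OC(C)=O)C[C@]12C | intermediate
37 | tert-butyl (5S,7S,8S,9R,10R,13E)-7-acetoxy-2-hydroxy-3-oxocleroda-1,4(18),13-trien-15-oate | C=C1C(=O)C(O)=C[C@@H]2[C@@](C)(CC/C(C)=C/C(=O)OC(C)(C)C)[C@H](C)[C@@H](OC(C)=O)C[C@]12C | intermediate
38 | (5S,7S,8S,9R,10R,13E)-7-acetoxy-2-hydroxy-3-oxocleroda-1,4(18),13-trien-15-oic acid | C=C1C(=O)C(O)=C[C@@H]2[C@@](C)(CC/C(C)=C/C(=O)O)[C@H](C)[C@@H](OC(C)=O)C[C@]12C | target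

Total step count: 25 (24 in the main line and 1 for fragment 28).
Longest linear sequence: 24 steps (steps 1–19 and 21–25, from 1 to 38).

Steps most likely to fail

Step 17. Hydrogen may be transferred from the tin hydride to the crowded C10 radical before ring A closes, or the tin hydride may consume the vinyl ketone. The fallback removes every hydride donor and changes both chain carrier and termination. It sets out from 23, which is treated with BEt3 and a trace of air in dry benzene. Ethyl radicals add to the C=S group, the C10 radical is released and cyclises as before. BEt3 then captures the C2 α-keto radical at oxygen, which gives the diethylboron enolate F1 and a new ethyl radical that carries the chain. Protonolysis of the enolate by the free hydroxyls or on work-up comes back to the route at 24.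

Step 8. C-alkylation of a tetrasubstituted enolate wedged between quaternary C5 and tertiary C8 may be slow. O-alkylation, proton transfer to the iodo ester or approach from the α face could then compete. The fallback replaces the polar SN2 step by a radical addition with an early transition state. It sets out from 10, to which the electrophilic ethoxycarbonylmethyl radical (ethyl iodoacetate, BEt3/air or visible-light photoredox initiation) adds at C9, again anti to the C8 methyl. Iodine transfer and loss of the silyl group come back to the route at 12. No new compound arises (F0).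

Step 2. Hydride may attack the carbonyl (1,2-attack), or methanol may be lost with aromatisation before or during O-acylation. The fallback avoids a free enolate. It sets out from 3, where RhCl(PPh3)3-catalysed 1,4-hydrosilylation with Et3SiH gives the triethylsilyl dienol ether F2. This enters the same asymmetric allylation in its intermolecular, fluoride-triggered form (diallyl carbonate, Bu4N[Ph3SiF2], Pd2(dba)3, (R)-t-BuPHOX) and comes back to the route at 6.

Further compounds
F1 | step 17 | diethylboron enolate (C2=C3) of decalone 24 | c3ccccc3SCC1C(OB(CC)CC)=CC[C@@H]2[C@@](C)(CCO)[C@H](C)[C@@H](O)C[C@]12C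
F0 | step 8 | none | none
F2 | step 2 | (4,4-dimethoxy-2,6-dimethylcyclohexa-1,5-dien-1-yl)oxytriethylsilane | CC[Si](CC)(CC)OC1=C(C)CC(OC)(OC)C=C1C
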